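The numbers in the tables were computed from invented constants; noise was put on by code.

Over 40 min, a flask of G, Q and J had to be foreseen, charged with more Q than two earlier runs.

in all of them: G 0.81 M

| run | J | Q | remark | time |
|---|---|---|---|---|
| summer | 0.60 equiv | 1 equiv | run made earlier |  |
| midnight | 0.60 equiv | 1.5 equiv | run made earlier |  |
| flask | 0.600 equiv | 2.00 equiv |  | 40 min |

| run | time / min | G / % | Z / % |
|---|---|---|---|
| summer | 10.0 | 51.2 | 16.6 |
| summer | 20.0 | 52.6 | 16.3 |
| summer | 30.0 | 51.3 | 15.6 |
| summer | 40.0 | 51.8 | 15.0 |
| summer | 50.0 | 52.3 | 15.5 |
| midnight | 4.00 | 56.8 | 20.4 |
| midnight | 8.00 | 55.8 | 13.9 |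
| midnight | 15.0 | 56.3 | 14.4 |
| midnight | 25.0 | 55.5 | 13.3 |
| midnight | 50.0 | 56.0 | 14.7 |

(standard deviation of a reading: 0.5 percentage points)

1. why nothing more happens at 40 min, or that something still does (all of G has reacted / J has run out first / forward and back rates have come level / it is still moving)
2. how much of the G has reacted by 40 min
3. how much Z there is at 40 min, in percent of the G charged
4. how much L there is at 40 min, in percent of the G charged

- the numbers in the tables scatter with a standard deviation of 0.5 percentage points
- the reaction counts as stopped when no species that holds the G changes by six tenths of a point or more over the second half of the time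

The readings held something odd. In the summer run G stayed level within the scatter at a mean of 51.8%, and in the midnight run at 56.1%. The J charged was 0.60 equiv, yet the summer run lost 48.2% of its G, and the midnight run, with more Q, lost less, 43.9%.

I took J as the limiting reagent, one J taking one G or one Q, so that the missing J had gone to Q. By that balance I reckoned 88.2% of the Q remaining in the summer run and 89.3% in the midnight run. I supposed that c_G and c_Q each fall at a rate proportional to c_J times their own value. Dividing one rate by the other then removes c_J and time. The two runs gave 5.21 and 5.10. Their mean, 5.16, is my selectivity factor S, the logarithm of the fraction of G left over the logarithm of the fraction of Q left.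

For the flask I tried G left at 60.0%. S then leaves Q at 90.6%, and the J balance puts G at 58.9%. I took the midpoint, 59.4%, which is 40.6% conversion. The late summer readings put Z at 31.9% of the reacted G, so I expected 13.0% Z and, taking the rest as L, 27.6% L.

The forecast, judging that “J is the limiting reagent”, said J has run out first, with 40% conversion, 12.8% Z and 27.2% L.

The flask gave this outcome: J has run out first, with 0% of the J left at 40.0 min, 40.7% conversion, 13.1% Z and 27.6% L.

    G + J → Z (k = 0.310 /M/s)
    Q + J → E (k = 0.0600 /M/s)
    Z ⇌ L (K = 2.10, k = 0.00470 /s)

Read from this flask's end state at 40.0 min, 59.3% of G and 90.4% of Q, S was 5.18. In this flask G stopped short mainly through the depletion of J to 0% of its charge: the run without it reached 100% conversion against 40.7%, while the run without the turning of Q + J into E reached 60.0%, which is a part of the gap. A flask like this one with 2.40 equiv of J kept 29.9% of its Q, from which S gives 0.197% of G, and it held 0.195%.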